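## Structural features

The target is a cis-fused 2-benzoxepin-1-one: cyclohexane ring A (C-5a, C-6, C-7, C-8, C-9, C-9a) shares the C-5a–C-9a bond with ring B, a seven-membered lactone (C-1 carbonyl, O-2, C-3H2, C-4, C-5) whose C-4=C-5 double bond carries the free carboxylic acid on C-4. Four stereocentres run in a row around ring A: C-9 (R; tertiary OH on the face of the C-1 carbonyl, CH2O on the other face), C-9a (S) and C-5a (R), which are cis-fused, and C-6 (S), whose isopropyl group is trans to the C-5 arm on C-5a. The primary oxygen on the C-9 CH2 group is esterified by an (E)-2-(hydroxymethyl)propenoic acid whose β-carbon is bonded to C-1′ of cyclohexene ring C. Ring C has its double bond at C-2′=C-3′, a hydroxymethyl group on C-3′ and an isopropyl group on C-6′ that is cis to the arm on C-1′ (1′R,6′S), the opposite of the trans relation in ring A. Fragile features are the two 2-(oxymethyl)acrylate units (allylic C–O bonds open to SN2′ attack), the γ-hydrogens at C-5a and C-1′ (allylic and vinylogous to an ester), and the seven-membered lactone, which a free C-9 CH2OH could convert into a five-membered lactone. The real difficulties are ring B, a medium-ring lactone with a trisubstituted endocyclic enoate beside two stereocentres, and the cis relation in ring C, which runs against the usual approach of a reagent anti to an existing isopropyl group. In ring B, C-4 lies between the O–CH2 carbon C-3 and the alkene carbon C-5; without C-4 the ring is the six-membered enol lactone 14 (O–CH=CH), and the key step puts C-4 back, with its carboxyl group, as a carbenoid carbon.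

## Logic of the disconnections

36 to 35. Two Si–O bonds and the O–alkyl bond of the silylethyl ester are cut. All three masks fall to fluoride in one operation, so no acid or base meets the lactone and the acrylates at the end. The forward step needs a fluoride source of low basicity.

35 to 32 and 33. The ester C(=O)–O bond at the C-9 CH2O oxygen is cut. This splits the molecule into two halves of similar size, both traceable to 4. The forward step must acylate a primary hydroxyl beside a free tertiary hydroxyl and a lactone without acyl transfer, and must not remove the C-1′ hydrogen of the activated acid.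

33 to 21. Only the two ketal C–O bonds are cut. The diol has to be masked through the carbenoid step, and an isopropylidene ketal is the one group that picks the 1,2-diol out of an earlier triol. The forward hydrolysis must be short and cold.

21 to 14 and 19. The C-3–C-4 and C-4–C-5 bonds are cut and C-4 leaves with its ester. Ring B contracts to a six-membered enol lactone, so a medium-ring lactonisation is replaced by a cyclodehydration. The forward step must cyclopropanate only the enol ester double bond, open the ring-fusion bond of the cyclopropane (this needs the bromine endo), and deliver hydride to the oxygen-bearing allyl terminus.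

19 to 18, 16 and 15. The C–Br bond, the C=N2 unit and the ester C–O bond are cut in turn. This leads to a commercial alcohol. The bromodiazo ester is thermally labile, so it must be made cold and used at once.

14 to 12. The O-2–C-3 bond of the enol ester is cut. The precursor is a cis aldehyde acid on ring A. The forward dehydration must be non-acidic (ketal) and must not epimerise C-9a.

12 to 10. C-1 and C-3 are re-joined through one extra carbon as a cyclohexenone. The different oxidation levels of C-1 (acid) and C-3 (aldehyde) are thereby encoded in one ring. Ozonolysis followed by periodate must cleave the C=C and then only the 1,2-dicarbonyl. The allylic oxygen must therefore be at the ketone level before cleavage; at the alcohol level periodate would leave an aldehyde on C-9a.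

10 to 9, 8 and 6. The oxidation level, the ketal, then the C-9–CH2 bond and the CH2–O bond are removed. C-9 becomes a ketone and its two substituents come from a hydroxymethyl anion equivalent. The nucleophile must enter from the convex face of the cis-fused bicycle.

6 to 4 and 5. The C-9a–C-1 and C-5a–C-5 bonds are cut (Diels–Alder). One step then sets C-9a and C-5a cis to each other and trans to the isopropyl group. The forward step needs an acid catalyst that a silyl dienol ether survives.

4 to 3, then 1 and 2. The C-2=C-3 bond of the enone (aldol condensation) and then the bond between the aldehyde α-carbon and the β-carbon of 2 (Michael addition) are cut. C-6 is the only stereocentre and is set by an amine catalyst.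

32 to 31, 30, 29, 28 and 27. The acid is unmasked from its methyl ester, the second silyl ether is removed, the Cα–CH2OH bond is cut (Stille coupling), then the Cβ=Cα bond (Wittig olefination). This leads to a one-carbon alcohol on C-1′. The aldehyde between them is α-branched and β,γ-unsaturated, so it must be consumed in the flask in which it forms.

27 to 26 and 25. The C-1′–H and CH2–O bonds are cut (hydroboration), then the exocyclic C=CH2 (methylenation). C-1′ is thus set by delivery of hydrogen anti to the isopropyl group. This is the one way in which the usual facial bias gives the cis arrangement.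

25 to 24, 23 and 4. The allylic oxygen is shifted back (oxidative 1,3-transposition), the silyl ether is removed and the C-3′–CH2 bond is cut. Ring C then rests on the same 4 as ring A. The new carbinol centre need not be controlled because the transposition erases it.

## Other disconnections considered

Alternative 1: ring C by an endo Diels–Alder reaction. Cut: C-1′–C-6′ and C-4′–C-5′. Forward key step: the terminal diene of trienoate A2 adds 2 under an N-protonated B-aryl oxazaborolidine (a chiral boron Lewis acid) to give the cis acetyl cyclohexene A1.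
- In its favour: ring C and both its stereocentres arise in one step, in the cis sense that substrate control resists; the arm is in place from the start, so no aldehyde like 28 is needed.
- Against it here: A2 is an electron-poor, cross-conjugated triene, a weak partner for an enone under a cationic Lewis acid that can also ionise allylic silyl ethers. A2 itself needs about six steps. The acetyl group of A1 must become isopropyl by methylenation of an epimerisable ketone and a selective hydrogenation beside two other alkenes.
- Comparison: the chosen plan takes C-6′ from 4 and sets C-1′ by hydroboration anti to isopropyl (steps 13 to 21, nine steps). Alternative 1 relies on catalyst control; the chosen plan on substrate control. Step count is about equal. On convergence, and on avoiding aldehyde 28, alternative 1 is the better. It does not touch ring B and could replace steps 13 to 21 without changing the key step.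

Alternative 2: iodo-β-lactonisation. Cut: the tertiary C-9–O bond and a C–I bond. Forward key step: acid A4, with an exocyclic methylene on C-9, is treated with I2 and aqueous NaHCO3; the carboxylate oxygen adds to C-9 and iodine to the CH2, giving the cis-fused iodomethyl β-lactone A3.
- In its favour: the C-9 configuration follows from the cis fusion of a four-membered ring, not from facial selectivity. The strained lactone can later pass its acyl group to the C-3 oxygen to close ring B.
- Against it here: the iodide of A3 is neopentyl, so its exchange for the acrylate oxygen is slow. β-Lactones lose CO2 on warming and open with nucleophiles. A4 needs the ring B arm built through an epimerisable C-5a aldehyde. A five-membered iodolactone can compete under equilibrating conditions.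
- Comparison: the chosen plan sets C-9 by addition to the convex face of ketone 6 (step 4), which yields both oxygens ready for use. On certainty of the C-9 configuration, and on precedent for ring B closure (acyl transfer against carbon insertion), alternative 2 is the better. On step count the chosen plan is shorter, since it needs no iodide exchange and no separate arm synthesis.

Alternative 3: Ireland–Claisen ring contraction. Cut: the ring-fusion C-9a–C-5a bond. Forward key step: the silyl ketene acetal of the ten-membered (E)-allylic lactone A6 rearranges through a boat-like transition state to the cis vinyl acid A5.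
- In its favour: C-9a and C-5a are set cis, and trans to isopropyl, by a pericyclic transition state. The carboxyl carbon is in place at the right oxidation level and no carbon is discarded.
- Against it here: A6 needs a medium-ring lactonisation and about eight steps. The vinyl group of A5 must still be grown into the ring B arm. Dihydroxylation of the exocyclic methylene tends to place oxygen on the open face, which is the wrong one for C-9. Ring B remains unmade.
- Comparison: step 3 of the chosen plan builds ring A with both anchor carbons of ring B in one cycloaddition from 4, with the same relative configuration. On atom economy alternative 3 is the better, since the chosen plan loses one carbon as formic acid. On step count and on the route to ring B the chosen plan is the better.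

Key step: step 12

Remark on the chemistry: the silyloxy-bearing carbon of 6 to 9 is drawn as in the endo adduct; either epimer converges at enone 10.

## Steps

Step 1
Reactants: 1 3-methylbutanal; 2 but-3-en-2-one
Product: 3 (2S)-5-oxo-2-(propan-2-yl)hexanal
Conditions: (S)-2-(methoxydiphenylmethyl)pyrrolidine (5 mol%), ethyl 3,4-dihydroxybenzoate (20 mol%), neat, 4 °C
Reagents that add atoms: none
Why: Enamine-catalysed Michael addition; the diarylmethyl group shields one face of the E-enamine, so the enone should add to the other face and give the (S) centre (future C-6 and C-6′); the enantiomeric catalyst is available if the sense proves opposite.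

Step 2
Reactants: 3 (2S)-5-oxo-2-(propan-2-yl)hexanal
Product: 4 (4S)-4-(propan-2-yl)cyclohex-2-en-1-one
Conditions: LiOH (0.1 equiv), i-PrOH, rt
Reagents that add atoms: none
Why: Intramolecular aldol condensation of the methyl ketone onto the aldehyde; ring closure should outpace enolisation of the aldehyde, so the stereocentre is kept.

Step 3
Reactants: 4 (4S)-4-(propan-2-yl)cyclohex-2-en-1-one; 5 (E)-1-(trimethylsilyloxy)buta-1,3-diene
Product: 6 (4S,4aS,8S,8aR)-4-isopropyl-8-(trimethylsilyloxy)-3,4,4a,5,8,8a-hexahydronaphthalen-1(2H)-one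
Conditions: HN(SO2CF3)2 (3 mol%), 5 (2 equiv), CH2Cl2, −78 to −40 °C
Reagents that add atoms: none
Why: Diels–Alder reaction catalysed by the silyl triflimide formed in the flask, a Lewis acid that silyl dienol ethers tolerate; the diene adds anti to the isopropyl group and gives the cis ring fusion (C-9a and C-5a of the target), with the oxygenated diene terminus bonded to the enone α-carbon.

Step 4
Reactants: 6 (4S,4aS,8S,8aR)-4-isopropyl-8-(trimethylsilyloxy)-3,4,4a,5,8,8a-hexahydronaphthalen-1(2H)-one
Product: 8 cis-fused 1-(hydroxymethyl)-4-isopropyl-1,2,3,4,4a,5,8,8a-octahydronaphthalene-1,8-diol (1-OH cis to the C-8a–C-8 bond), via silyl carbinol 7 (not isolated)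
Conditions: (i-PrO)Me2SiCH2MgCl, CeCl3, THF, −78 to 0 °C; then KF, KHCO3, 30% H2O2, THF/MeOH, rt
Reagents that add atoms: (isopropoxydimethylsilyl)methylmagnesium chloride CC(C)O[Si](C)(C)C[Mg]Cl; hydrogen peroxide OO
Why: 1,2-Addition of a hydroxymethyl anion equivalent, then Tamao–Fleming oxidation; the nucleophile should enter from the convex face, anti to the axial C-8a–C-8 bond, which sets C-9 of the target with OH cis to the future C-1; CeCl3 curbs enolisation and KF also removes the trimethylsilyl ether.

Step 5
Reactants: 8 cis-fused 1-(hydroxymethyl)-4-isopropyl-1,2,3,4,4a,5,8,8a-octahydronaphthalene-1,8-diol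
Product: 9 isopropylidene ketal of 8 across the 1-OH and the CH2OH (8-OH free)
Conditions: Me2C(OMe)2, pyridinium p-toluenesulfonate (5 mol%), acetone, rt
Reagents that add atoms: 2,2-dimethoxypropane COC(C)(C)OC
Why: Ketalisation under thermodynamic control; the five-membered dioxolane of the 1,2-diol is preferred over a six-membered ketal, which leaves the allylic alcohol free.

Step 6
Reactants: 9 isopropylidene ketal of 8
Product: 10 cis-fused cyclohexenone from 9 (the C-8 carbinol oxidised to the conjugated ketone)
Conditions: 1,1,1-triacetoxy-1,1-dihydro-1,2-benziodoxol-3(1H)-one, NaHCO3, CH2Cl2, 0 °C to rt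
Reagents that add atoms: none
Why: Hypervalent iodine oxidation of a secondary allylic alcohol; the buffer keeps the C-9a hydrogen, now α to a ketone, from epimerising.

Step 7
Reactants: 10 cis-fused cyclohexenone from 9
Product: 12 cis aldehyde acid (CO2H on C-9a and CH2CHO on C-5a of ring A; ketal intact), via keto dialdehyde 11 (not isolated)
Conditions: O3, CH2Cl2/MeOH, −78 °C; Me2S, to rt; then NaIO4, THF/H2O, 0 °C to rt
Reagents that add atoms: ozone [O-][O+]=O; water O
Why: Ozonolysis of the enone, then periodate cleavage of the hydrated 1,2-dicarbonyl only; the isolated aldehyde is not a periodate substrate, so C-1 ends as the acid and C-3 as the aldehyde, and one carbon leaves as formic acid.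

Step 8
Reactants: 12 cis aldehyde acid
Product: 14 isopropylidene ketal of (4aR,5S,8R,8aS)-8-hydroxy-8-(hydroxymethyl)-5-isopropyl-4a,5,6,7,8,8a-hexahydro-1H-isochromen-1-one, via lactol mesylate 13 (not isolated)
Conditions: MeSO2Cl, Et3N, CH2Cl2, −20 to 20 °C
Reagents that add atoms: none
Why: Cyclodehydration: the ring (hydroxy lactone) tautomer is sulfonylated and loses methanesulfonic acid under amine, as in glycal formation from 2-deoxy lactols; the conditions are non-acidic, so the ketal should survive.

Step 9
Reactants: 15 2-(trimethylsilyl)ethanol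
Product: 16 2-(trimethylsilyl)ethyl bromoacetate
Conditions: BrCH2COBr, pyridine, CH2Cl2, 0 °C
Reagents that add atoms: bromoacetyl bromide BrCC(Br)=O
Why: Acylation of a primary alcohol by an acid bromide.

Step 10
Reactants: 16 2-(trimethylsilyl)ethyl bromoacetate
Product: 18 2-(trimethylsilyl)ethyl diazoacetate, via alkylated ditosylhydrazine 17 (not isolated)
Conditions: TsNHNHTs, 1,8-diazabicyclo[5.4.0]undec-7-ene (DBU), THF, 0 °C
Reagents that add atoms: N,N′-bis(p-tolylsulfonyl)hydrazine Cc1ccc(cc1)S(=O)(=O)NNS(=O)(=O)c1ccc(C)cc1
Why: Diazo ester synthesis from a bromoacetate: N-alkylation of the ditosylhydrazine, then base-induced loss of two sulfinates.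

Step 11
Reactants: 18 2-(trimethylsilyl)ethyl diazoacetate
Product: 19 2-(trimethylsilyl)ethyl bromodiazoacetate
Conditions: N-bromosuccinimide, DBU, CH2Cl2, 0 °C, 10 min; cold filtration through silica; solution used at once
Reagents that add atoms: N-bromosuccinimide BrN1C(=O)CCC1=O
Why: Electrophilic bromination of the deprotonated diazo carbon; the halodiazo ester is thermally labile and is therefore kept cold and not stored.

Step 12
Reactants: 14 isopropylidene ketal of (4aR,5S,8R,8aS)-8-hydroxy-8-(hydroxymethyl)-5-isopropyl-4a,5,6,7,8,8a-hexahydro-1H-isochromen-1-one; 19 2-(trimethylsilyl)ethyl bromodiazoacetate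
Product: 21 isopropylidene ketal of 2-(trimethylsilyl)ethyl (5aR,6S,9R,9aS)-9-hydroxy-9-(hydroxymethyl)-6-isopropyl-1-oxo-1,3,5a,6,7,8,9,9a-octahydro-2-benzoxepine-4-carboxylate, via bromocyclopropane 20 (not isolated)
Conditions: Rh2(esp)2 (1 mol%; esp = α,α,α′,α′-tetramethyl-1,3-benzenedipropanoate), 19 (1.5 equiv, cold solution added over 1 h), CH2Cl2, 0 °C; then Et3SiH (3 equiv), 2,6-di-tert-butyl-4-methylpyridine (1.5 equiv), (CF3)2CHOH co-solvent, 0 to 40 °C
Reagents that add atoms: none
Why: Proposed new method: the electrophilic carbenoid formed from 19 on divalent rhodium adds to the enol ester C=C of 14, the only electron-rich alkene, from the convex face; by analogy with donor/acceptor carbenoids the ester should sit exo and the bromine endo in 20. An endo bromide is the one whose loss is coupled to disrotatory opening of the ring-fusion bond, with the ring oxygen lone pair assisting, so the six-membered ring becomes a seven-membered acyloxy-stabilised allyl cation with the ester on its central carbon; hexafluoroisopropanol is there to support this ionisation. Et3SiH is added only after the diazo compound is consumed, because Si–H insertion would otherwise intercept the carbenoid, and should deliver hydride to the oxygen-bearing terminus, where the charge resides, as in reductions of Ferrier-type allyl oxocarbenium ions; this leaves C-4=C-5 conjugated with the new ester. Ring B is thus formed by expansion, not by cyclisation: the bond shared by the lactone and the cyclopropane is cleaved and the carbenoid carbon ends bonded to C-3 and C-5. No stereocentre is created, the four of ring A are untouched and the cyclopropane centres are transient. The closest known reactions are the rhodium-catalysed halodiazoacetate cyclopropanation and ring expansion of indoles to quinoline-3-carboxylates and the ring expansion of glycal-derived halocyclopropanes to oxepines; silane capture of this cation is the untested part. The step needs chemoselective cyclopropanation and hydride capture at the O-substituted terminus; the ring oxygen directs both, and the hindered pyridine buffers HBr so that the ketal survives.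

Step 13
Reactants: 4 (4S)-4-(propan-2-yl)cyclohex-2-en-1-one
Product: 23 (4S)-1-(hydroxymethyl)-4-isopropylcyclohex-2-en-1-ol (C-1 epimers), via silyl carbinol 22 (not isolated)
Conditions: (i-PrO)Me2SiCH2MgCl, THF, 0 °C; then KF, KHCO3, 30% H2O2, THF/MeOH, rt
Reagents that add atoms: (isopropoxydimethylsilyl)methylmagnesium chloride CC(C)O[Si](C)(C)C[Mg]Cl; hydrogen peroxide OO
Why: Grignard 1,2-addition to the enone and Tamao–Fleming oxidation; the configuration of the new carbinol does not matter because step 15 erases it.

Step 14
Reactants: 23 (4S)-1-(hydroxymethyl)-4-isopropylcyclohex-2-en-1-ol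
Product: 24 (4S)-1-{[(tert-butyldimethylsilyl)oxy]methyl}-4-isopropylcyclohex-2-en-1-ol (C-1 epimers)
Conditions: t-BuMe2SiCl, imidazole, CH2Cl2, 0 °C
Reagents that add atoms: tert-butyldimethylsilyl chloride CC(C)(C)[Si](C)(C)Cl
Why: Selective silylation of the primary hydroxyl; the tertiary allylic hydroxyl stays free for the transposition.

Step 15
Reactants: 24 (4S)-1-{[(tert-butyldimethylsilyl)oxy]methyl}-4-isopropylcyclohex-2-en-1-ol
Product: 25 (6S)-3-{[(tert-butyldimethylsilyl)oxy]methyl}-6-isopropylcyclohex-2-en-1-one
Conditions: pyridinium chlorochromate C5H5NH[CrO3Cl], NaOAc, 4 Å molecular sieves, CH2Cl2, rt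
Reagents that add atoms: none
Why: Babler–Dauben oxidative 1,3-transposition (sigmatropic shift of the chromate ester, then oxidation); the acetate buffer is there to spare the stereocentre, which is now α to the ketone.

Step 16
Reactants: 25 (6S)-3-{[(tert-butyldimethylsilyl)oxy]methyl}-6-isopropylcyclohex-2-en-1-one
Product: 26 tert-butyl{[(4S)-4-isopropyl-3-methylidenecyclohex-1-en-1-yl]methoxy}dimethylsilane
Conditions: Cp2Ti(μ-Cl)(μ-CH2)AlMe2, pyridine, THF/toluene, −40 to 0 °C
Reagents that add atoms: μ-chloro-μ-methylene-bis(cyclopentadienyl)titanium dimethylaluminium C[Al-]1(C)C[Ti]([Cl+]1)(C1C=CC=C1)C1C=CC=C1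
Why: Carbonyl methylenation by the titanium methylidene that pyridine releases from the chloride-bridged titanium–aluminium reagent (the bridge is drawn as an aluminate–chloronium pair); the reagent is not basic and pyridine ties up the dimethylaluminium chloride, so the α-stereocentre should not enolise.

Step 17
Reactants: 26 tert-butyl{[(4S)-4-isopropyl-3-methylidenecyclohex-1-en-1-yl]methoxy}dimethylsilane
Product: 27 [(1R,6S)-3-{[(tert-butyldimethylsilyl)oxy]methyl}-6-isopropylcyclohex-2-en-1-yl]methanol
Conditions: 9-borabicyclo[3.3.1]nonane dimer, THF, 0 °C to rt; then NaOH, 30% H2O2, 0 °C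
Reagents that add atoms: hydrogen peroxide OO
Why: Hydroboration–oxidation of the 1,1-disubstituted exocyclic alkene; the bulky borane should add from the face opposite the neighbouring isopropyl group, so hydrogen enters C-1′ anti to isopropyl and the CH2OH ends cis to it (1′R); the trisubstituted ring alkene is too hindered for this borane.

Step 18
Reactants: 27 [(1R,6S)-3-{[(tert-butyldimethylsilyl)oxy]methyl}-6-isopropylcyclohex-2-en-1-yl]methanol
Product: 29 methyl (2Z)-2-bromo-3-[(1R,6S)-3-{[(tert-butyldimethylsilyl)oxy]methyl}-6-isopropylcyclohex-2-en-1-yl]prop-2-enoate, via aldehyde 28 (not isolated)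
Conditions: 1,1,1-triacetoxy-1,1-dihydro-1,2-benziodoxol-3(1H)-one, NaHCO3, CH2Cl2, 0 °C; then Ph3P=C(Br)CO2Me, rt
Reagents that add atoms: methyl bromo(triphenylphosphoranylidene)acetate COC(=O)C(Br)=P(c1ccccc1)(c1ccccc1)c1ccccc1
Why: Oxidation and Wittig olefination in one flask keep the life of the α-branched β,γ-unsaturated aldehyde short; the stabilised α-bromo ylide should give the (Z)-bromo enoate, in which the ring is trans to the ester.

Step 19
Reactants: 29 methyl (2Z)-2-bromo-3-[(1R,6S)-3-{[(tert-butyldimethylsilyl)oxy]methyl}-6-isopropylcyclohex-2-en-1-yl]prop-2-enoate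
Product: 30 methyl (2E)-2-(hydroxymethyl)-3-[(1R,6S)-3-{[(tert-butyldimethylsilyl)oxy]methyl}-6-isopropylcyclohex-2-en-1-yl]prop-2-enoate
Conditions: Bu3SnCH2OH, Pd(PPh3)4 (5 mol%), 1,4-dioxane, 85 °C
Reagents that add atoms: (tributylstannyl)methanol CCCC[Sn](CCCC)(CCCC)CO
Why: Stille coupling on zerovalent palladium replaces bromine by CH2OH with retention of the alkene geometry.

Step 20
Reactants: 30 methyl (2E)-2-(hydroxymethyl)-3-[(1R,6S)-3-{[(tert-butyldimethylsilyl)oxy]methyl}-6-isopropylcyclohex-2-en-1-yl]prop-2-enoate
Product: 31 methyl (2E)-2-{[(tert-butyldimethylsilyl)oxy]methyl}-3-[(1R,6S)-3-{[(tert-butyldimethylsilyl)oxy]methyl}-6-isopropylcyclohex-2-en-1-yl]prop-2-enoate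
Conditions: t-BuMe2SiCl, imidazole, CH2Cl2, rt
Reagents that add atoms: tert-butyldimethylsilyl chloride CC(C)(C)[Si](C)(C)Cl
Why: Silylation of the primary allylic alcohol, so that the acid cannot acylate itself in step 23.

Step 21
Reactants: 31 methyl (2E)-2-{[(tert-butyldimethylsilyl)oxy]methyl}-3-[(1R,6S)-3-{[(tert-butyldimethylsilyl)oxy]methyl}-6-isopropylcyclohex-2-en-1-yl]prop-2-enoate
Product: 32 (2E)-2-{[(tert-butyldimethylsilyl)oxy]methyl}-3-[(1R,6S)-3-{[(tert-butyldimethylsilyl)oxy]methyl}-6-isopropylcyclohex-2-en-1-yl]prop-2-enoic acid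
Conditions: LiOH·H2O, THF/MeOH/H2O, rt; then 0.5 M HCl to pH 4
Reagents that add atoms: lithium hydroxide [Li+].[OH-]
Why: Saponification of the methyl ester; the silyl ethers tolerate hydroxide and the brief mild acidification.

Step 22
Reactants: 21 isopropylidene ketal of 2-(trimethylsilyl)ethyl (5aR,6S,9R,9aS)-9-hydroxy-9-(hydroxymethyl)-6-isopropyl-1-oxo-1,3,5a,6,7,8,9,9a-octahydro-2-benzoxepine-4-carboxylate
Product: 33 2-(trimethylsilyl)ethyl (5aR,6S,9R,9aS)-9-hydroxy-9-(hydroxymethyl)-6-isopropyl-1-oxo-1,3,5a,6,7,8,9,9a-octahydro-2-benzoxepine-4-carboxylate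
Conditions: CF3CO2H/H2O (9:1), CH2Cl2, 0 °C
Reagents that add atoms: none
Why: Acid hydrolysis of the ketal, kept short and cold; in the preferred chair of ring A the CH2OH is axial and anti to the axial lactone carbonyl, so acyl transfer to a five-membered lactone needs a ring flip and should be slow.

Step 23
Reactants: 32 (2E)-2-{[(tert-butyldimethylsilyl)oxy]methyl}-3-[(1R,6S)-3-{[(tert-butyldimethylsilyl)oxy]methyl}-6-isopropylcyclohex-2-en-1-yl]prop-2-enoic acid; 33 2-(trimethylsilyl)ethyl (5aR,6S,9R,9aS)-9-hydroxy-9-(hydroxymethyl)-6-isopropyl-1-oxo-1,3,5a,6,7,8,9,9a-octahydro-2-benzoxepine-4-carboxylate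
Product: 35 bis(tert-butyldimethylsilyl) ether 2-(trimethylsilyl)ethyl ester of the target, via mixed anhydride 34 (not isolated)
Conditions: 2,4,6-Cl3C6H2COCl, Et3N, THF, 0 °C; then 33, 4-(dimethylamino)pyridine, toluene, 0 °C to rt
Reagents that add atoms: none
Why: Yamaguchi esterification through the mixed anhydride; only the primary hydroxyl of 33 should react, the tertiary one being too hindered.

Step 24
Reactants: 35 bis(tert-butyldimethylsilyl) ether 2-(trimethylsilyl)ethyl ester of the target
Product: 36 (5aR,6S,9R,9aS)-9-hydroxy-9-({[(2E)-2-(hydroxymethyl)-3-[(1R,6S)-3-(hydroxymethyl)-6-isopropylcyclohex-2-en-1-yl]prop-2-enoyl]oxy}methyl)-6-isopropyl-1-oxo-1,3,5a,6,7,8,9,9a-octahydro-2-benzoxepine-4-carboxylic acid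
Conditions: [(Me2N)3S][Me3SiF2], DMF, 0 °C to rt; aqueous NH4Cl
Reagents that add atoms: none
Why: Fluoride cleaves both silyl ethers and fragments the silylethyl ester (fluorosilane and ethene); the difluorosilicate is a fluoride source of low basicity, which spares the lactone and the acrylates.

## Compound list

1 | 3-methylbutanal | CC(C)CC=O | starting material
2 | but-3-en-2-one | CC(=O)C=C | starting material
3 | (2S)-5-oxo-2-(propan-2-yl)hexanal | CC(C)[C@@H](C=O)CCC(C)=O | intermediate
4 | (4S)-4-(propan-2-yl)cyclohex-2-en-1-one | CC(C)[C@@H]1CCC(=O)C=C1 | intermediate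
5 | (E)-1-(trimethylsilyloxy)buta-1,3-diene | C=C/C=C/O[Si](C)(C)C | starting material
6 | (4S,4aS,8S,8aR)-4-isopropyl-8-(trimethylsilyloxy)-3,4,4a,5,8,8a-hexahydronaphthalen-1(2H)-one | CC(C)[C@@H]1CCC(=O)[C@H]2[C@@H](O[Si](C)(C)C)C=CC[C@@H]12 | intermediate
7 | tertiary carbinol from 6 with CH2SiMe2(O-i-Pr) on C-1 | CC(C)[C@@H]1CC[C@](O)(C[Si](C)(C)OC(C)C)[C@H]2[C@@H](O[Si](C)(C)C)C=CC[C@@H]12 | intermediate (not isolated)
8 | cis-fused 1-(hydroxymethyl)-4-isopropyl-1,2,3,4,4a,5,8,8a-octahydronaphthalene-1,8-diol | CC(C)[C@@H]1CC[C@](O)(CO)[C@H]2[C@@H](O)C=CC[C@@H]12 | intermediate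
9 | isopropylidene ketal of 8 (1-O and CH2O) | CC(C)[C@@H]1CC[C@]3(COC(C)(C)O3)[C@H]2[C@@H](O)C=CC[C@@H]12 | intermediate
10 | cis-fused cyclohexenone from 9 | CC(C)[C@@H]1CC[C@]3(COC(C)(C)O3)[C@H]2C(=O)C=CC[C@@H]12 | intermediate
11 | keto dialdehyde (C(=O)CHO on C-9a, CH2CHO on C-5a) | CC(C)[C@@H]1CC[C@]3(COC(C)(C)O3)[C@@H](C(=O)C=O)[C@H]1CC=O | intermediate (not isolated)
12 | cis aldehyde acid (CO2H on C-9a, CH2CHO on C-5a) | CC(C)[C@@H]1CC[C@]3(COC(C)(C)O3)[C@@H](C(=O)O)[C@H]1CC=O | intermediate
13 | lactol mesylate of 12 | CC(C)[C@@H]1CC[C@]3(COC(C)(C)O3)[C@H]2C(=O)OC(OS(C)(=O)=O)C[C@@H]12 | intermediate (not isolated)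
14 | isopropylidene ketal of (4aR,5S,8R,8aS)-8-hydroxy-8-(hydroxymethyl)-5-isopropyl-4a,5,6,7,8,8a-hexahydro-1H-isochromen-1-one | CC(C)[C@@H]1CC[C@]3(COC(C)(C)O3)[C@H]2C(=O)OC=C[C@@H]12 | intermediate
15 | 2-(trimethylsilyl)ethanol | C[Si](C)(C)CCO | starting material
16 | 2-(trimethylsilyl)ethyl bromoacetate | BrCC(=O)OCC[Si](C)(C)C | intermediate
17 | 2-(trimethylsilyl)ethyl [1,2-bis(p-tolylsulfonyl)hydrazinyl]acetate | Cc1ccc(cc1)S(=O)(=O)NN(CC(=O)OCC[Si](C)(C)C)S(=O)(=O)c1ccc(C)cc1 | intermediate (not isolated)
18 | 2-(trimethylsilyl)ethyl diazoacetate | [N-]=[N+]=CC(=O)OCC[Si](C)(C)C | intermediate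
19 | 2-(trimethylsilyl)ethyl bromodiazoacetate | [N-]=[N+]=C(Br)C(=O)OCC[Si](C)(C)C | intermediate
20 | bromocyclopropane from 14 (cyclopropane centres transient, not assigned) | CC(C)[C@@H]1CC[C@]3(COC(C)(C)O3)[C@H]2C(=O)OC4C([C@@H]12)C4(Br)C(=O)OCC[Si](C)(C)C | intermediate (not isolated)
21 | isopropylidene ketal of 2-(trimethylsilyl)ethyl (5aR,6S,9R,9aS)-9-hydroxy-9-(hydroxymethyl)-6-isopropyl-1-oxo-1,3,5a,6,7,8,9,9a-octahydro-2-benzoxepine-4-carboxylate | CC(C)[C@@H]1CC[C@]3(COC(C)(C)O3)[C@H]2C(=O)OCC(C(=O)OCC[Si](C)(C)C)=C[C@@H]12 | intermediate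
22 | (4S)-1-[(isopropoxydimethylsilyl)methyl]-4-isopropylcyclohex-2-en-1-ol | CC(C)[C@@H]1CCC(O)(C[Si](C)(C)OC(C)C)C=C1 | intermediate (not isolated)
23 | (4S)-1-(hydroxymethyl)-4-isopropylcyclohex-2-en-1-ol | CC(C)[C@@H]1CCC(O)(CO)C=C1 | intermediate
24 | (4S)-1-{[(tert-butyldimethylsilyl)oxy]methyl}-4-isopropylcyclohex-2-en-1-ol | CC(C)[C@@H]1CCC(O)(CO[Si](C)(C)C(C)(C)C)C=C1 | intermediate
25 | (6S)-3-{[(tert-butyldimethylsilyl)oxy]methyl}-6-isopropylcyclohex-2-en-1-one | CC(C)[C@@H]1CCC(CO[Si](C)(C)C(C)(C)C)=CC1=O | intermediate
26 | tert-butyl{[(4S)-4-isopropyl-3-methylidenecyclohex-1-en-1-yl]methoxy}dimethylsilane | CC(C)[C@@H]1CCC(CO[Si](C)(C)C(C)(C)C)=CC1=C | intermediate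
27 | [(1R,6S)-3-{[(tert-butyldimethylsilyl)oxy]methyl}-6-isopropylcyclohex-2-en-1-yl]methanol | CC(C)[C@@H]1CCC(CO[Si](C)(C)C(C)(C)C)=C[C@@H]1CO | intermediate
28 | (1R,6S)-3-{[(tert-butyldimethylsilyl)oxy]methyl}-6-isopropylcyclohex-2-ene-1-carbaldehyde | CC(C)[C@@H]1CCC(CO[Si](C)(C)C(C)(C)C)=C[C@@H]1C=O | intermediate (not isolated)
29 | methyl (2Z)-2-bromo-3-[(1R,6S)-3-{[(tert-butyldimethylsilyl)oxy]methyl}-6-isopropylcyclohex-2-en-1-yl]prop-2-enoate | CC(C)[C@@H]1CCC(CO[Si](C)(C)C(C)(C)C)=C[C@@H]1/C=C(\Br)C(=O)OC | intermediate
30 | methyl (2E)-2-(hydroxymethyl)-3-[(1R,6S)-3-{[(tert-butyldimethylsilyl)oxy]methyl}-6-isopropylcyclohex-2-en-1-yl]prop-2-enoate | CC(C)[C@@H]1CCC(CO[Si](C)(C)C(C)(C)C)=C[C@@H]1/C=C(\CO)C(=O)OC | intermediate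
31 | methyl (2E)-2-{[(tert-butyldimethylsilyl)oxy]methyl}-3-[(1R,6S)-3-{[(tert-butyldimethylsilyl)oxy]methyl}-6-isopropylcyclohex-2-en-1-yl]prop-2-enoate | CC(C)[C@@H]1CCC(CO[Si](C)(C)C(C)(C)C)=C[C@@H]1/C=C(\CO[Si](C)(C)C(C)(C)C)C(=O)OC | intermediate
32 | (2E)-2-{[(tert-butyldimethylsilyl)oxy]methyl}-3-[(1R,6S)-3-{[(tert-butyldimethylsilyl)oxy]methyl}-6-isopropylcyclohex-2-en-1-yl]prop-2-enoic acid | CC(C)[C@@H]1CCC(CO[Si](C)(C)C(C)(C)C)=C[C@@H]1/C=C(\CO[Si](C)(C)C(C)(C)C)C(=O)O | intermediate
33 | 2-(trimethylsilyl)ethyl (5aR,6S,9R,9aS)-9-hydroxy-9-(hydroxymethyl)-6-isopropyl-1-oxo-1,3,5a,6,7,8,9,9a-octahydro-2-benzoxepine-4-carboxylate | CC(C)[C@@H]1CC[C@](O)(CO)[C@H]2C(=O)OCC(C(=O)OCC[Si](C)(C)C)=C[C@@H]12 | intermediate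
34 | mixed anhydride of 32 with 2,4,6-trichlorobenzoic acid | CC(C)[C@@H]1CCC(CO[Si](C)(C)C(C)(C)C)=C[C@@H]1/C=C(\CO[Si](C)(C)C(C)(C)C)C(=O)OC(=O)c1c(Cl)cc(Cl)cc1Cl | intermediate (not isolated)
35 | bis(tert-butyldimethylsilyl) ether 2-(trimethylsilyl)ethyl ester of the target | CC(C)[C@@H]1CC[C@](O)(COC(=O)/C(=C/[C@H]2C=C(CO[Si](C)(C)C(C)(C)C)CC[C@H]2C(C)C)CO[Si](C)(C)C(C)(C)C)[C@H]2C(=O)OCC(C(=O)OCC[Si](C)(C)C)=C[C@@H]12 | intermediate
36 | (5aR,6S,9R,9aS)-9-hydroxy-9-({[(2E)-2-(hydroxymethyl)-3-[(1R,6S)-3-(hydroxymethyl)-6-isopropylcyclohex-2-en-1-yl]prop-2-enoyl]oxy}methyl)-6-isopropyl-1-oxo-1,3,5a,6,7,8,9,9a-octahydro-2-benzoxepine-4-carboxylic acid | CC(C)[C@@H]1CC[C@](O)(COC(=O)/C(=C/[C@H]2C=C(CO)CC[C@H]2C(C)C)CO)[C@H]2C(=O)OCC(C(=O)O)=C[C@@H]12 | target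

## Step count and least certain steps

Total step count: 24 steps.
Longest linear sequence: 13 steps (steps 1, 2, 13 to 21, 23, 24). The line through the bicyclic core (steps 1 to 8, 12, 22 to 24) has 12.

Step 12 (key step, proposed new method). Most likely to go wrong: bromide loss may not occur in the ring-expanding sense, because the exo-bromo diastereomer cannot open this way and the donor–acceptor cyclopropane can instead break its O–C–C(ester) bond. Hydride may also be delivered to the other allyl terminus, or the silyl bromide may strip the ketal. Fallback by known chemistry, setting out from 14: ozonolysis (O3, then Me2S) cleaves the enol ester C=C, and the formyl ester hydrolyses on NaHCO3 work-up to the lower aldehyde acid F1. Wittig olefination with Ph3P=C(Br)CO2CH2CH2SiMe3 gives the (Z)-bromoacrylate acid F2. Stille coupling with Bu3SnCH2OH and Pd(PPh3)4 gives the hydroxy acid F3. Yamaguchi lactonisation at high dilution closes the seven-membered ring and returns to the route at 21.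

Step 3. Most likely to go wrong: the silyl dienol ether may be consumed by protodesilylation or polymerisation faster than the weakly dienophilic cyclohexenone reacts, or the stepwise pathway may stop at the open-chain Michael adduct.

Step 4. Most likely to go wrong: enolisation of the hindered ketone, with epimerisation at the ring fusion or β-elimination of the silyloxy group, may outrun addition. Fallback, setting out from 6: Corey–Chaykovsky epoxidation with Me3S+ I− and n-BuLi should deliver CH2 from the convex face and give the spiro-epoxide F4. KOH in DMSO/H2O opens it at CH2 and removes the silyl ether, returning to 8.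

Step 17. Most likely to go wrong: hydroboration of the conjugated diene may take place in the 1,4-sense or at the ring alkene, or facial selectivity may be too low, giving the trans alcohol. Fallback, setting out from 25: LiBH(s-Bu)3 at −78 °C gives the cis allylic alcohol F5, and ClCO2Me with pyridine gives the carbonate F6. Tsuji–Trost alkylation of nitromethane with Pd(PPh3)4 (zerovalent palladium) proceeds by double inversion, with palladium anti to isopropyl and the nucleophile anti to palladium, and gives the cis nitromethyl compound F7. A Nef reaction (NaOMe, then TiCl3 with NH4OAc) gives 28, which rejoins step 18 at the Wittig stage.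

Step 23. Most likely to go wrong: acyl transfer within 33 after a ring flip, or γ-deprotonation of the activated acid with double-bond migration and loss of the C-1′ configuration. Fallback, setting out from 33: 2,4,6-triisopropylbenzenesulfonyl chloride and pyridine give the primary sulfonate F8. DBU closes the spiro-epoxide F9, with the C-9–O bond untouched. The caesium salt of 32 (Cs2CO3, DMF, 50 °C) opens F9 at CH2 and returns to 35 without an activated acyl derivative.

## Further compounds

F1 | step 12 | cis aldehyde acid one carbon shorter than 12 (CHO on C-5a, CO2H on C-9a; ketal intact) | CC(C)[C@@H]1CC[C@]3(COC(C)(C)O3)[C@@H](C(=O)O)[C@H]1C=O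
F2 | step 12 | (Z)-2-bromoacrylate 2-(trimethylsilyl)ethyl ester on C-5a with free C-9a acid | CC(C)[C@@H]1CC[C@]3(COC(C)(C)O3)[C@@H](C(=O)O)[C@H]1/C=C(\Br)C(=O)OCC[Si](C)(C)C
F3 | step 12 | (E)-2-(hydroxymethyl)acrylate 2-(trimethylsilyl)ethyl ester on C-5a with free C-9a acid | CC(C)[C@@H]1CC[C@]3(COC(C)(C)O3)[C@@H](C(=O)O)[C@H]1/C=C(\CO)C(=O)OCC[Si](C)(C)C
F4 | step 4 | spiro-epoxide of 6 at C-1 (oxygen cis to the C-8a–C-8 bond) | CC(C)[C@@H]1CC[C@]3(CO3)[C@H]2[C@@H](O[Si](C)(C)C)C=CC[C@@H]12
F5 | step 17 | (1R,6S)-3-{[(tert-butyldimethylsilyl)oxy]methyl}-6-isopropylcyclohex-2-en-1-ol | CC(C)[C@@H]1CCC(CO[Si](C)(C)C(C)(C)C)=C[C@@H]1O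
F6 | step 17 | methyl carbonate of F5 | CC(C)[C@@H]1CCC(CO[Si](C)(C)C(C)(C)C)=C[C@@H]1OC(=O)OC
F7 | step 17 | cis (1R,6S)-1-(nitromethyl)-3-{[(tert-butyldimethylsilyl)oxy]methyl}-6-isopropylcyclohex-2-ene | CC(C)[C@@H]1CCC(CO[Si](C)(C)C(C)(C)C)=C[C@@H]1C[N+](=O)[O-]
F8 | step 23 | primary 2,4,6-triisopropylbenzenesulfonate of 33 | CC(C)[C@@H]1CC[C@](O)(COS(=O)(=O)c4c(C(C)C)cc(C(C)C)cc4C(C)C)[C@H]2C(=O)OCC(C(=O)OCC[Si](C)(C)C)=C[C@@H]12
F9 | step 23 | spiro-epoxide from the C-9 oxygen and its CH2 in the lactone of 33 | CC(C)[C@@H]1CC[C@]3(CO3)[C@H]2C(=O)OCC(C(=O)OCC[Si](C)(C)C)=C[C@@H]12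
A1 | alternative 1 | methyl (2E)-3-[cis-6-acetyl-3-(silyloxymethyl)cyclohex-2-en-1-yl]-2-(silyloxymethyl)prop-2-enoate | COC(=O)/C(=C/[C@H]1C=C(CO[Si](C)(C)C(C)(C)C)CC[C@H]1C(C)=O)CO[Si](C)(C)C(C)(C)C
A2 | alternative 1 | methyl (2E,4E)-2,6-bis(silyloxymethyl)hepta-2,4,6-trienoate | COC(=O)/C(CO[Si](C)(C)C(C)(C)C)=C/C=C/C(=C)CO[Si](C)(C)C(C)(C)C
A3 | alternative 2 | cis-fused iodomethyl β-lactone with the open ring B arm | CC(C)[C@@H]1CC[C@@]3(CI)OC(=O)[C@H]3[C@H]1/C=C(\CO[Si](C)(C)C(C)(C)C)C(=O)OCC[Si](C)(C)C
A4 | alternative 2 | cis β,γ-unsaturated acid with exocyclic methylene on C-9 and the open ring B arm | CC(C)[C@@H]1CCC(=C)[C@@H](C(=O)O)[C@H]1/C=C(\CO[Si](C)(C)C(C)(C)C)C(=O)OCC[Si](C)(C)C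
A5 | alternative 3 | cis-2-vinylcyclohexanecarboxylic acid with exocyclic methylene and isopropyl group | CC(C)[C@@H]1CCC(=C)[C@@H](C(=O)O)[C@H]1C=C
A6 | alternative 3 | ten-membered (E)-allylic lactone | CC(C)[C@@H]1CCC(=C)CC(=O)OC/C=C/1
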